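Read the theta run at 49 min: it holds 0.516 M of product from 1.00 M of substrate, and that reading is of use once you see how the flask got there. Here is what stands on the bench and what is asked.

| flask | substrate | reagent | catalyst | time |
|---|---|---|---|---|
| theta | 1.00 M | 1.50 M | 0.100 M |  |
| beta | 0.500 M | 1.00 M | 0.100 M |  |
| zeta | 1.50 M | 1.50 M | 0.100 M |  |
| eta | 1.00 M | 0.750 M | 0.100 M |  |
| gamma | 1.00 M | 0.430 M | 0.100 M | 49 min |

| run | time / min | [product] / M |
|---|---|---|
| theta run | 3.7 | 0.010 |
| theta run | 11 | 0.063 |
| theta run | 22 | 0.184 |
| theta run | 34 | 0.352 |
| theta run | 49 | 0.516 |
| beta run | 3.7 | 0.008 |
| beta run | 11 | 0.027 |
| beta run | 22 | 0.082 |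
| beta run | 34 | 0.151 |
| beta run | 49 | 0.223 |
| zeta run | 3.7 | 0.014 |
| zeta run | 11 | 0.097 |
| zeta run | 22 | 0.291 |
| zeta run | 34 | 0.553 |
| zeta run | 49 | 0.816 |
| eta run | 3.7 | 0.014 |
| eta run | 11 | 0.061 |
| eta run | 22 | 0.155 |
| eta run | 34 | 0.278 |
| eta run | 49 | 0.427 |

(scatter of a reading: 0.005 M)

- Overall: substrate + reagent -> product, with catalyst as catalyst.
- Constant volume, constant temperature.
- Bound and free are read together.
- "The second partner" is reagent.
- An order is taken over about fifteen percent of the charge, up and down.

- how the opening rate goes with [substrate] round the charge of the theta run: the exponent of the rate at two percent of substrate gone to product (one fixed amount of product, the same in the runs compared)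
- how the opening rate goes with [reagent] round the charge of the theta run: the exponent of the rate at two percent of substrate gone to product
- the beta run starts with 0.500 M less of substrate and of reagent than the theta run, and with no product. Compared where both hold the same amount of substrate, once fifteen percent of what the beta run was charged with has turned into product, is the beta run faster, slower or alike (within a tenth)?
- product in the gamma run at 49 min, as a share of the substrate charged

Run the theta flask in slow motion. In the first instants it makes 0.010 M in 3.7 min, which as a share of its substrate is 0.00270 /min. In the middle, take c(substrate) as the charge minus c(product). Between 34 min and 49 min its logarithm falls at 0.0195 /min. Call this the working constant, the pseudo-first-order constant of the awake flask; this reading is faster than the opening figure, so in the theta run something was still switching on in the first minutes. Carry that line back to the charge and you get a lag of 11.7 min: from 22 min on, the theta readings lie as if the flask had idled that long and then run at the working constant.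

Now the end. The overall equation takes one reagent per substrate, and the gamma run has 0.430 M of reagent against 1.00 M of substrate. Reagent is therefore the limiting reagent, and the ceiling is 43.0 % of the substrate. The theta constant and lag would give gamma 51.7 % at 49 min, above that ceiling, so the constant must sag.

The eta run shows the sag. Over the same window its constant reads 0.0154 /min at a mean c(reagent) of 0.397 M, while theta's mean is 1.07 M. Read as a saturation curve, these two give a half-effect c(reagent) of 0.197 M. My own reckoning takes gamma's typical reagent as half its charge, 0.215 M. That gives a constant of 0.0120 /min and, with theta's lag, 36.1 % of the substrate.

The forecast puts the opening order in substrate at 0.7 (0.4 to 1.05) and the opening order in reagent at 0.1 (−0.2 to 0.4). It calls the beta run slower at matched substrate, and it gives the gamma run 30 % (24 % to 36 %), on the view that “reagent hardly matters early and seems to saturate”. My figure stands higher than its centre.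

The gamma run gives 33.6 % of its substrate as product at 49 min; the opening order in substrate is 0.63, the opening order in reagent is 0.084, and the beta run is slower at matched substrate.

    active catalyst + reagent ⇌ catalyst-reagent complex, settled at all times (16.70 /M)
    catalyst-reagent complex + substrate → product + active catalyst (0.1506 /M/min)
    catalyst → active catalyst (0.08340 /min)
    substrate + reagent + product → 2 product (0.01686 /M²/min)

The step that turns substrate, reagent and product into more product makes no difference worth a point to that gamma figure. Behind theta's lag, gamma's result means a constant of 0.0110 /min, lower than the theta working constant. The zeta run has theta's reagent charge of 1.50 M; theta's lag and working constant put a quarter of its substrate at 26.5 min, and the zeta run reached it at 25.5 min.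

The earlier runs and the new flask were computed for substances that don't exist.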